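The vessel is what differs here: a closed flask, a stirred tank, a plug-flow tube, and a flask into which substrate is dosed.

in all of them: enzyme 6.6 µM
- Wednesday's: substrate 0.066 M; run made earlier
- Sunday's: substrate 0.092 M; run made earlier
- Saturday's: substrate 0.15 M; run made earlier
- beta: substrate 0.066 M; everything together in a closed stirred flask, run for 40 min; time 40 min
- theta: substrate 0.066 M; one stirred flow tank at steady state, fed with the mixture as stated, mean residence time 40 min
- delta: substrate 0.066 M; a tube with plug flow, the mixed feed as stated, residence time 40 min; time 40 min
- zeta: substrate 0.066 M (fed, over 32.0 min); all but substrate at the start; substrate goes in evenly over 32.0 min, the run ends at 40 min; time 40 min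

- Wednesday's (time / min: target / %, substrate / %): 10.0: 42.7, 36.2; 20.0: 36.8, 10.3; 30.0: 22.2, 2.4; 40.0: 11.0, 0.5
- Sunday's (time / min: target / %, substrate / %): 2.00: 12.4, 85.7; 4.00: 23.1, 73.1; 10.0: 39.5, 41.0; 25.0: 29.8, 6.3
- Saturday's (time / min: target / %, substrate / %): 6.00: 25.1, 68.1; 12.0: 35.8, 42.6; 20.0: 36.3, 19.2; 25.0: 32.0, 10.8

(each reading ± 0.3 percentage points)

- the set-up with the highest amount of target at the outlet or at the end, in percent of the substrate put in ("none" if the first two lie within 2 percentage points) (beta / theta / delta / zeta / none)
- amount of target at the outlet or at the end, in percent of the substrate put in, beta
- amount of target at the outlet or at the end, in percent of the substrate put in, theta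
- amount of target at the outlet or at the end, in percent of the substrate put in, delta
- amount of target at the outlet or at the end, in percent of the substrate put in, zeta

- the stated concentrations are those of everything mixed, before any reaction; amounts are the same in each set-up
- the feed brings no volume worth counting
- the earlier runs were made in a closed, stirred flask

Two colleagues argue over the dosed flask, zeta. The first reads Wednesday's run, which has beta's charge: target stands at 42.7 % after 10.0 min, but at 11.0 % after 40.0 min. Zeta has the same enzyme and the same clock, he says, so dosing merely delays things, and he puts zeta near that last reading, with beta and delta.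

The second asks where target must end up. Between 30.0 min and 40.0 min of Wednesday's run, target drops from 22.2 % to 11.0 % while substrate drops from 2.4 % to 0.5 %, so the target lost is both drops together. Divided by the mean target level and the minutes, these readings give a loss constant of about 0.0789 min⁻¹.

Her rule is the dosing ceiling: the target level at which loss per minute equals supply per minute, that is, the share of the charge fed per minute divided by the loss constant. In zeta, counting fed substrate as converted at once, it is 39.6 %. The time scale of the approach is about 12.7 min, shorter than the feed of 32.0 min. Her estimate takes target at the ceiling when the feed ends and lets it decay over the remaining 8.00 min, which gives a bare tail of 21.1 %, still more than his 11.0 %.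

The forecast takes her side: zeta 28.3 %, between 26.3 % and 30.3 %; theta 20.3 %; beta and delta 11 %; best zeta. Its ground is that “low substrate favours late formation of target”. Its zeta figure stands above her bare tail, for it adds target from substrate still in the flask.

The simulation gives zeta 29.1 %, theta 20.6 %, beta 11.5 % and delta 11.5 %, so zeta is best and the forecast held. The delay the first colleague spoke of is real earlier on: at 20.0 min, beta holds 36.8 % of target against zeta's 23.3 %.

    substrate + enzyme → target + enzyme, rate k1*[substrate]*[enzyme]/(1 + ([substrate]/Km1)) (0.0982 M, k = 21800 M⁻¹ min⁻¹)
    enzyme + target → enzyme + over-reaction product (k = 11600 M⁻¹ min⁻¹)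

The enzyme's turning of target into over-reaction product is the main reason zeta's target ends so far below the charge: the run without that step gives 91.3 % instead of 29.1 %. That step is the ceiling's loss term, pseudo-first-order at fixed enzyme. At the end of the feed, after 32.0 min, zeta's target stood at 32.7 %, below the ceiling, with 24.7 % of substrate still in the flask.

A neighbour of zeta holds 2.6 × 10⁻⁵ M of enzyme, so the loss constant, scaled with the enzyme, is 0.311 min⁻¹, the ceiling is 10.1 %, and the bare tail is 0.836 %. The simulation gives 1.90 %, above that bare tail, as in zeta.

The readings were computed for substances that don't exist, noise included.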